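**Strategy.** Everything rests on opening the butenolide at O1–C2 and O1–C5. Its quaternary C5 holds the lactone oxygen and a single carboxyl carbon, the array that remains when C6 of a six-membered 2-pyranone is expelled from the ring. Face-selective oxygen transfer to the C5=C6 enol-ester bond of a flat, stereocentre-free pyranone core, then acid-triggered migration of the lactone acyl group to the new C5 oxygen, contracts the ring, sets C5 and frees C6 as a formyl group in one operation. The precursor is 3-methoxy-4-[3,4-bis(benzyloxy)phenyl]-5-(chromanylmethyl)-2-pyranone with the (S)-chromanol as its benzyl ether, built from a chalcone by α-dimethoxymethylation, ester aldol addition and acid cyclisation.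

Key step: step 9

Remark (numbering): O1, C2(=O), C3(OMe), C4(aryl), C5, C6 are the lactone locants of the pyranone and are kept for the butenolide; systematic furanone names call the same C5 "C2".

Remark (starting material): 2,2-dimethyl-2H-chromene-6-carbonitrile (1) is assumed to be purchased; it is otherwise reached in two steps from 4-cyanophenol and 3-chloro-3-methylbut-1-yne.

Remark (design): the chromanol is carried as a benzyl ether, which withstands the acid used in steps 8 and 9 and falls with the catechol benzyl ethers in the last step. The rearrangement is run with a protic acid, the manifold in which enol ester epoxides rearrange by acyl transfer with retention.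

**Step 1**
Reactants: 1 2,2-dimethyl-2H-chromene-6-carbonitrile
Product: 2 (3S,4S)-3,4-epoxy-2,2-dimethylchroman-6-carbonitrile
Conditions: (S,S)-[Mn(salen)]Cl, i.e. chloro[(S,S)-N,N'-bis(3,5-di-tert-butylsalicylidene)cyclohexane-1,2-diaminato]manganese (trivalent manganese, 3 mol%), aq. NaOCl (pH 11.3, Na2HPO4), 4-phenylpyridine N-oxide, CH2Cl2, 0 °C
Reagents that add atoms: sodium hypochlorite, [Na+].[O-]Cl
Why: Jacobsen–Katsuki epoxidation, for which 2,2-dimethylchromenes are the privileged cis-alkene class; the (S,S)-salen ligand should deliver oxygen to the face that gives the (3S,4S)-epoxide and thereby fixes the later (S)-carbinol carbon.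

**Step 2**
Reactants: 2 (3S,4S)-3,4-epoxy-2,2-dimethylchroman-6-carbonitrile
Product: 3 (3S)-3-hydroxy-2,2-dimethylchroman-6-carbonitrile
Conditions: H2 (1 atm), 10% Pd/C, EtOAc, rt, stopped after one equivalent of H2
Reagents that add atoms: none
Why: Hydrogenolysis of an aryl-substituted epoxide cleaves only the benzylic C4–O bond, so the C3–O bond and its (S) configuration are untouched, and an aryl nitrile is not reduced at one atmosphere in a neutral solvent within the time needed.

**Step 3**
Reactants: 3 (3S)-3-hydroxy-2,2-dimethylchroman-6-carbonitrile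
Product: 4 (3S)-3-(benzyloxy)-2,2-dimethylchroman-6-carbonitrile
Conditions: NaH, BnBr, Bu4NI (cat.), THF–DMF, 0 °C to rt
Reagents that add atoms: benzyl bromide, BrCc1ccccc1
Why: Williamson etherification of the secondary alkoxide, with no base-sensitive group present; the ether oxygen keeps its configuration because no bond to C3 is made or broken.

**Step 4**
Reactants: 4 (3S)-3-(benzyloxy)-2,2-dimethylchroman-6-carbonitrile
Product: 6 (3S)-3-(benzyloxy)-2,2-dimethylchroman-6-carbaldehyde, via N-aluminio aldimine 5 (not isolated)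
Conditions: i-Bu2AlH (1.2 equiv), toluene, −78 °C; then 1 M HCl, 0 °C
Reagents that add atoms: water, O; diisobutylaluminium hydride, CC(C)C[AlH]CC(C)C (its aluminium and isobutyl groups are carried only in 5)
Why: Partial reduction of an aryl nitrile with i-Bu2AlH stops at the N-aluminio aldimine, which is hydrolysed to the aldehyde on acidic work-up.

**Step 5**
Reactants: 6 (3S)-3-(benzyloxy)-2,2-dimethylchroman-6-carbaldehyde; 7 3,4-bis(benzyloxy)acetophenone
Product: 8 (E)-1-[3,4-bis(benzyloxy)phenyl]-3-[(3S)-3-(benzyloxy)-2,2-dimethylchroman-6-yl]prop-2-en-1-one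
Conditions: KOH, EtOH–THF, 40 °C
Reagents that add atoms: none
Why: Claisen–Schmidt condensation of a methyl ketone with a non-enolisable aryl aldehyde, in which dehydration of the aldol gives the (E)-enone.

**Step 6**
Reactants: 8 (E)-1-[3,4-bis(benzyloxy)phenyl]-3-[(3S)-3-(benzyloxy)-2,2-dimethylchroman-6-yl]prop-2-en-1-one
Product: 10 1-[3,4-bis(benzyloxy)phenyl]-2-{[(3S)-3-(benzyloxy)-2,2-dimethylchroman-6-yl]methyl}-3,3-dimethoxypropan-1-one (both epimers at C2), via triethylsilyl enol ether 9 (not isolated)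
Conditions: Et3SiH (1.1 equiv), (Ph3P)3RhCl (1 mol%), THF, 50 °C; volatiles removed; then HC(OMe)3, BF3·OEt2, CH2Cl2, −78 °C
Reagents that add atoms: trimethyl orthoformate, COC(OC)OC; triethylsilane, CC[SiH](CC)CC (its silicon is carried only in 9)
Why: Rhodium-catalysed 1,4-hydrosilylation of the enone gives the silyl enol ether regiospecifically at the carbon that becomes C5, and its Mukaiyama-type reaction with the dimethoxycarbenium ion from the orthoformate installs C6 at the aldehyde oxidation level without base, so the β-keto acetal cannot lose methoxide by β-elimination; the new α-stereocentre is of no consequence.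

**Step 7**
Reactants: 10 1-[3,4-bis(benzyloxy)phenyl]-2-{[(3S)-3-(benzyloxy)-2,2-dimethylchroman-6-yl]methyl}-3,3-dimethoxypropan-1-one; 11 methyl methoxyacetate
Product: 12 methyl 3-[3,4-bis(benzyloxy)phenyl]-4-{[(3S)-3-(benzyloxy)-2,2-dimethylchroman-6-yl]methyl}-3-hydroxy-2,5,5-trimethoxypentanoate (mixture at C2, C3 and C4)
Conditions: 11, LiN(i-Pr)2, THF, −78 °C; anhydrous CeCl3, −78 °C; then 10; AcOH, −78 °C
Reagents that add atoms: none
Why: Aldol addition of the cerium-modified lithium enolate of an α-alkoxy ester to the ketone forms the C3–C4 bond, the weakly basic, oxophilic enolate favouring addition over enolisation of the hindered α-branched ketone; the three new stereocentres are all erased in step 8.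

**Step 8**
Reactants: 12 methyl 3-[3,4-bis(benzyloxy)phenyl]-4-{[(3S)-3-(benzyloxy)-2,2-dimethylchroman-6-yl]methyl}-3-hydroxy-2,5,5-trimethoxypentanoate
Product: 14 4-[3,4-bis(benzyloxy)phenyl]-5-{[(3S)-3-(benzyloxy)-2,2-dimethylchroman-6-yl]methyl}-3-methoxy-2H-pyran-2-one, via formyl pentenoate 13 (not isolated)
Conditions: p-TsOH·H2O (0.2 equiv), toluene, 70 °C
Reagents that add atoms: none
Why: Acid unmasks the aldehyde and dehydrates the tertiary benzylic carbinol, after which the ester carbonyl oxygen closes onto the protonated formyl group, water is lost to a 2-methoxypyrylium ion and demethylation leaves the 2-pyranone, as in the known acid cyclisation of 5-oxopent-2-enoates and their acetals; both alkene isomers funnel through the enal tautomer 13.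

**Step 9**
Reactants: 14 4-[3,4-bis(benzyloxy)phenyl]-5-{[(3S)-3-(benzyloxy)-2,2-dimethylchroman-6-yl]methyl}-3-methoxy-2H-pyran-2-one
Product: 16 (2S)-3-[3,4-bis(benzyloxy)phenyl]-2-{[(3S)-3-(benzyloxy)-2,2-dimethylchroman-6-yl]methyl}-4-methoxy-5-oxo-2,5-dihydrofuran-2-carbaldehyde (the 5-formyl butenolide), via epoxy lactone 15 (not isolated)
Conditions: D-fructose-derived ketone 1,2:4,5-di-O-isopropylidene-β-D-erythro-2,3-hexodiulo-2,6-pyranose (0.5 equiv), Oxone (2KHSO5·KHSO4·K2SO4), K2CO3, Bu4NHSO4, Na2B4O7/Na2EDTA buffer, MeCN–CH2(OMe)2, 0 °C; extractive work-up; then p-TsOH (10 mol%), CH2Cl2, 0 °C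
Reagents that add atoms: potassium peroxymonosulfate, [K+].[O-]S(=O)(=O)OO
Why: Proposed new method: the dioxirane formed in situ from the ketone and KHSO5 transfers oxygen to the C5=C6 enol-ester bond to give epoxy lactone 15, and the protic acid then opens the protonated epoxide at the acylal carbon C6 (assisted by the O1 lone pair), whereupon the C5 hydroxyl adds to the C2 carbonyl and the bridged tetrahedral intermediate collapses with C2–O1 cleavage, so that the lactone acyl group moves from the old ring oxygen to the C5 oxygen and C6 is left as the formyl group. The closest known chemistry is the chiral-dioxirane (Shi) epoxidation of enol esters and the protic-acid-induced rearrangement of enol ester epoxides to α-acyloxy carbonyl compounds with retention; neither has been shown on a 2-pyranone. The butenolide ring closes by 5-exo-trig attack of the C5 oxygen on the C2 carbonyl carbon. The C5 stereocentre is set only by the face of oxygen transfer, which the chiral ketone controls through its spiro transition state: with C6–H in the place of the vinylic hydrogen of a 1-substituted cycloalkene (the class that gives (R,R)-1-phenylcyclohexene oxide with this ketone), the D-fructose-derived ketone should deliver oxygen to the face that becomes (S) at C5, and the enantiomeric ketone is used if the sense proves opposite; the C5–O bond is never broken afterwards and the remote chromanyl centre has no influence. The step needs site selectivity for C5=C6 over C3=C4 and the arenes, secured by C3=C4 being tetrasubstituted, carbonyl-conjugated and shielded by the twisted aryl group while C5=C6 is a trisubstituted enol ester, and it needs acyl transfer in place of ionisation at C5, secured by catalytic protic acid at 0 °C, by the destabilising pair of oxygens on C6 next to a C5 cation, and by the ring geometry, which rules out the alternative 1,2-acyloxy shift with inversion.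

**Step 10**
Reactants: 16 (2S)-3-[3,4-bis(benzyloxy)phenyl]-2-{[(3S)-3-(benzyloxy)-2,2-dimethylchroman-6-yl]methyl}-4-methoxy-5-oxo-2,5-dihydrofuran-2-carbaldehyde
Product: 18 methyl (2S)-3-[3,4-bis(benzyloxy)phenyl]-2-{[(3S)-3-(benzyloxy)-2,2-dimethylchroman-6-yl]methyl}-4-methoxy-5-oxo-2,5-dihydrofuran-2-carboxylate, via carboxylic acid 17 (not isolated)
Conditions: NaClO2, NaH2PO4, 2-methyl-2-butene, t-BuOH–H2O, 0 °C to rt; extractive work-up; then Me3SiCHN2, MeOH–toluene, 0 °C
Reagents that add atoms: sodium chlorite, [Na+].[O-]Cl=O; trimethylsilyldiazomethane, C[Si](C)(C)C=[N+]=[N-]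
Why: Pinnick oxidation converts the non-enolisable aldehyde to the acid under mildly acidic conditions that leave the lactone, the enol ether and the quaternary stereocentre untouched, and trimethylsilyldiazomethane then methylates the acid without base.

**Step 11**
Reactants: 18 methyl (2S)-3-[3,4-bis(benzyloxy)phenyl]-2-{[(3S)-3-(benzyloxy)-2,2-dimethylchroman-6-yl]methyl}-4-methoxy-5-oxo-2,5-dihydrofuran-2-carboxylate
Product: 19 methyl (2S)-3-(3,4-dihydroxyphenyl)-2-{[(3S)-3-hydroxy-2,2-dimethylchroman-6-yl]methyl}-4-methoxy-5-oxo-2,5-dihydrofuran-2-carboxylate (target)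
Conditions: H2 (1 atm), Pd(OH)2/C, EtOAc–MeOH, rt
Reagents that add atoms: none
Why: Hydrogenolysis removes the two aryl benzyl ethers and the alkyl benzyl ether, while the tetrasubstituted, carbonyl-conjugated butenolide alkene and both stereocentres should not be affected.

**Compound list**

1 | 2,2-dimethyl-2H-chromene-6-carbonitrile | N#Cc1ccc2c(c1)C=CC(C)(C)O2 | starting material
2 | (3S,4S)-3,4-epoxy-2,2-dimethylchroman-6-carbonitrile | N#Cc1ccc2c(c1)[C@@H]1O[C@@H]1C(C)(C)O2 | intermediate
3 | (3S)-3-hydroxy-2,2-dimethylchroman-6-carbonitrile | N#Cc1ccc2c(c1)C[C@H](O)C(C)(C)O2 | intermediate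
4 | (3S)-3-(benzyloxy)-2,2-dimethylchroman-6-carbonitrile | N#Cc1ccc2c(c1)C[C@H](OCc1ccccc1)C(C)(C)O2 | intermediate
5 | N-(diisobutylaluminio) aldimine of aldehyde 6, i-Bu2Al–N=CH–[(3S)-3-(benzyloxy)-2,2-dimethylchroman-6-yl] | CC(C)C[Al](CC(C)C)N=Cc1ccc2c(c1)C[C@H](OCc1ccccc1)C(C)(C)O2 | intermediate
6 | (3S)-3-(benzyloxy)-2,2-dimethylchroman-6-carbaldehyde | O=Cc1ccc2c(c1)C[C@H](OCc1ccccc1)C(C)(C)O2 | intermediate
7 | 3,4-bis(benzyloxy)acetophenone | CC(=O)c1ccc(OCc2ccccc2)c(OCc2ccccc2)c1 | starting material
8 | (E)-1-[3,4-bis(benzyloxy)phenyl]-3-[(3S)-3-(benzyloxy)-2,2-dimethylchroman-6-yl]prop-2-en-1-one | O=C(/C=C/c1ccc2c(c1)C[C@H](OCc1ccccc1)C(C)(C)O2)c1ccc(OCc2ccccc2)c(OCc2ccccc2)c1 | intermediate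
9 | 1-[3,4-bis(benzyloxy)phenyl]-3-[(3S)-3-(benzyloxy)-2,2-dimethylchroman-6-yl]-1-(triethylsilyloxy)prop-1-ene | CC[Si](CC)(CC)OC(=CCc1ccc2c(c1)C[C@H](OCc1ccccc1)C(C)(C)O2)c1ccc(OCc2ccccc2)c(OCc2ccccc2)c1 | intermediate
10 | 1-[3,4-bis(benzyloxy)phenyl]-2-{[(3S)-3-(benzyloxy)-2,2-dimethylchroman-6-yl]methyl}-3,3-dimethoxypropan-1-one (both C2 epimers) | COC(OC)C(Cc1ccc2c(c1)C[C@H](OCc1ccccc1)C(C)(C)O2)C(=O)c1ccc(OCc2ccccc2)c(OCc2ccccc2)c1 | intermediate
11 | methyl methoxyacetate | COCC(=O)OC | starting material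
12 | methyl 3-[3,4-bis(benzyloxy)phenyl]-4-{[(3S)-3-(benzyloxy)-2,2-dimethylchroman-6-yl]methyl}-3-hydroxy-2,5,5-trimethoxypentanoate (mixture at C2, C3, C4) | COC(=O)C(OC)C(O)(c1ccc(OCc2ccccc2)c(OCc2ccccc2)c1)C(Cc1ccc2c(c1)C[C@H](OCc1ccccc1)C(C)(C)O2)C(OC)OC | intermediate
13 | methyl 3-[3,4-bis(benzyloxy)phenyl]-5-[(3S)-3-(benzyloxy)-2,2-dimethylchroman-6-yl]-4-formyl-2-methoxypent-3-enoate (alkene isomers, C2 racemic) | COC(=O)C(OC)C(c1ccc(OCc2ccccc2)c(OCc2ccccc2)c1)=C(C=O)Cc1ccc2c(c1)C[C@H](OCc1ccccc1)C(C)(C)O2 | intermediate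
14 | 4-[3,4-bis(benzyloxy)phenyl]-5-{[(3S)-3-(benzyloxy)-2,2-dimethylchroman-6-yl]methyl}-3-methoxy-2H-pyran-2-one | COC1=C(c2ccc(OCc3ccccc3)c(OCc3ccccc3)c2)C(Cc2ccc3c(c2)C[C@H](OCc2ccccc2)C(C)(C)O3)=COC1=O | intermediate
15 | (1R,6S)-5-[3,4-bis(benzyloxy)phenyl]-6-{[(3S)-3-(benzyloxy)-2,2-dimethylchroman-6-yl]methyl}-4-methoxy-2,7-dioxabicyclo[4.1.0]hept-4-en-3-one (the 5,6-epoxide of 14) | COC1=C(c2ccc(OCc3ccccc3)c(OCc3ccccc3)c2)[C@]2(Cc3ccc4c(c3)C[C@H](OCc3ccccc3)C(C)(C)O4)O[C@@H]2OC1=O | intermediate
16 | (2S)-3-[3,4-bis(benzyloxy)phenyl]-2-{[(3S)-3-(benzyloxy)-2,2-dimethylchroman-6-yl]methyl}-4-methoxy-5-oxo-2,5-dihydrofuran-2-carbaldehyde | O=C[C@@]1(Cc2ccc3c(c2)C[C@H](OCc2ccccc2)C(C)(C)O3)OC(=O)C(OC)=C1c1ccc(OCc2ccccc2)c(OCc2ccccc2)c1 | intermediate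
17 | (2S)-3-[3,4-bis(benzyloxy)phenyl]-2-{[(3S)-3-(benzyloxy)-2,2-dimethylchroman-6-yl]methyl}-4-methoxy-5-oxo-2,5-dihydrofuran-2-carboxylic acid | OC(=O)[C@@]1(Cc2ccc3c(c2)C[C@H](OCc2ccccc2)C(C)(C)O3)OC(=O)C(OC)=C1c1ccc(OCc2ccccc2)c(OCc2ccccc2)c1 | intermediate
18 | methyl (2S)-3-[3,4-bis(benzyloxy)phenyl]-2-{[(3S)-3-(benzyloxy)-2,2-dimethylchroman-6-yl]methyl}-4-methoxy-5-oxo-2,5-dihydrofuran-2-carboxylate | COC(=O)[C@@]1(Cc2ccc3c(c2)C[C@H](OCc2ccccc2)C(C)(C)O3)OC(=O)C(OC)=C1c1ccc(OCc2ccccc2)c(OCc2ccccc2)c1 | intermediate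
19 | methyl (2S)-3-(3,4-dihydroxyphenyl)-2-{[(3S)-3-hydroxy-2,2-dimethylchroman-6-yl]methyl}-4-methoxy-5-oxo-2,5-dihydrofuran-2-carboxylate | COC(=O)[C@@]1(Cc2ccc3c(c2)C[C@H](O)C(C)(C)O3)OC(=O)C(OC)=C1c1ccc(O)c(O)c1 | target

**Step count and risk**

Total: 11 steps. Longest linear sequence: 11 steps (1 to 19); 7 and 11 enter as purchased compounds.

Steps most likely to fail:

Step 9 (the proposed new method). What may go wrong: slow oxygen transfer to an electron-poor pyranone or transfer to the C3=C4 bond, poor facial discrimination, and, during the rearrangement, ionisation at C5 or a 1,2-shift from C5 to C6 in place of acyl transfer. The fallback uses known chemistry only, sets out from 7 and 6 and returns at 18, so that the pyranone is bypassed. Claisen condensation of 7 with dimethyl carbonate (NaH, THF) should give methyl 3-[3,4-bis(benzyloxy)phenyl]-3-oxopropanoate F1. Knoevenagel condensation of F1 with aldehyde 6 (piperidinium acetate) and conjugate reduction of the arylidene in the same flask with Hantzsch ester should give methyl 3-[3,4-bis(benzyloxy)phenyl]-2-{[(3S)-3-(benzyloxy)-2,2-dimethylchroman-6-yl]methyl}-3-oxopropanoate F2. Catalytic enantioselective α-hydroxylation of this β-keto ester (cinchona alkaloid catalyst with cumene hydroperoxide, the pseudo-enantiomer chosen that gives the (S)-carbinol) should give methyl (2S)-3-[3,4-bis(benzyloxy)phenyl]-2-{[(3S)-3-(benzyloxy)-2,2-dimethylchroman-6-yl]methyl}-2-hydroxy-3-oxopropanoate F3. Acylation of the tertiary alcohol with methoxyacetyl chloride (pyridine, DMAP) should give the methoxyacetate ester of F3, methyl (2S)-3-[3,4-bis(benzyloxy)phenyl]-2-{[(3S)-3-(benzyloxy)-2,2-dimethylchroman-6-yl]methyl}-2-(methoxyacetoxy)-3-oxopropanoate F4. Intramolecular aldol condensation of this α-acyloxy ketone (DBU, MeCN, 60 °C) closes the butenolide and delivers 18, which goes on to step 11. A minor C5 epimer would be a diastereomer of 18 and would be removed at that stage.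

Step 7. What may go wrong: enolisation of the hindered ketone in place of addition, followed by β-elimination of methoxide, or retro-aldol cleavage when the adduct warms.

Step 8. What may go wrong: incomplete ring closure because only the enoate isomer with the ester cis to C5 can lactonise, or acid-induced loss of benzyl groups on prolonged heating. The fallback separates unmasking from ring closure and activates the carboxyl group instead of relying on ester exchange; it sets out from 12 and returns at 14. Brief treatment of 12 with CF3CO2H–H2O in CH2Cl2 at rt should give the formyl pentenoate 13, this time isolated. Saponification (LiOH, THF–H2O, then acidification) should give 3-[3,4-bis(benzyloxy)phenyl]-5-[(3S)-3-(benzyloxy)-2,2-dimethylchroman-6-yl]-4-formyl-2-methoxypent-3-enoic acid F5. Carboxyl activation with 2-chloro-1-methylpyridinium iodide and Et3N (or Ac2O and Et3N) should acylate the dienolate oxygen intramolecularly, the known enol lactonisation of 5-oxo acids, to give 14.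

**Further compounds**

F1 | step 9 | methyl 3-[3,4-bis(benzyloxy)phenyl]-3-oxopropanoate | COC(=O)CC(=O)c1ccc(OCc2ccccc2)c(OCc2ccccc2)c1
F2 | step 9 | methyl 3-[3,4-bis(benzyloxy)phenyl]-2-{[(3S)-3-(benzyloxy)-2,2-dimethylchroman-6-yl]methyl}-3-oxopropanoate | COC(=O)C(Cc1ccc2c(c1)C[C@H](OCc1ccccc1)C(C)(C)O2)C(=O)c1ccc(OCc2ccccc2)c(OCc2ccccc2)c1
F3 | step 9 | methyl (2S)-3-[3,4-bis(benzyloxy)phenyl]-2-{[(3S)-3-(benzyloxy)-2,2-dimethylchroman-6-yl]methyl}-2-hydroxy-3-oxopropanoate | COC(=O)[C@@](C(=O)c1ccc(OCc2ccccc2)c(OCc2ccccc2)c1)(Cc1ccc2c(c1)C[C@H](OCc1ccccc1)C(C)(C)O2)O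
F4 | step 9 | methyl (2S)-3-[3,4-bis(benzyloxy)phenyl]-2-{[(3S)-3-(benzyloxy)-2,2-dimethylchroman-6-yl]methyl}-2-(methoxyacetoxy)-3-oxopropanoate | COC(=O)[C@@](C(=O)c1ccc(OCc2ccccc2)c(OCc2ccccc2)c1)(Cc1ccc2c(c1)C[C@H](OCc1ccccc1)C(C)(C)O2)OC(=O)COC
F5 | step 8 | 3-[3,4-bis(benzyloxy)phenyl]-5-[(3S)-3-(benzyloxy)-2,2-dimethylchroman-6-yl]-4-formyl-2-methoxypent-3-enoic acid | OC(=O)C(OC)C(c1ccc(OCc2ccccc2)c(OCc2ccccc2)c1)=C(C=O)Cc1ccc2c(c1)C[C@H](OCc1ccccc1)C(C)(C)O2
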